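**Retrosynthetic overview**

1. GA55 is traced back to a 19,10-lactone 2-en-1-one. The C7 acid is made last by oxidation of a C7 hydroxymethyl group, 3β-OH comes from β-face conjugate borylation–oxidation, and 1β-OH from α-face hydride delivery.
2. The enone lactone comes from an oxygen-bridged A/B adduct by hydrolysis of its C1 enol ether, β-elimination of the C3–O bridge bond and lactonisation of the freed C10–O onto C19.
3. The strategy rests on ring A: its oxygens on C10 and C3 stand 1,4 and the C4–C5 bond carries C19, so ring A is the six-membered ring of a 7-oxanorbornene built from a 3-methoxyfuran (C10, C1, C2, C3) and a (Z)-enoate (C5=C4). One intramolecular furan Diels–Alder reaction forms C5–C10 and C3–C4 and closes rings A and B.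
4. The cycloaddition precursor comes from an aldehyde by Still–Gennari olefination (C4=C5). C6 is set by catalyst-controlled hydroxymethylation, and C7 is kept as CH2OSiEt3 because a C7 ester next to the C5 aldehyde would be an enolised formyl ester, unfit for a base-mediated olefination. Ring D is closed by a SmI2 ketyl–alkyne cyclisation (C13–C16).
5. Ring C comes from 4,4-dimethoxycyclohexanone: Negishi coupling joins the furan to C9, asymmetric hydrogenation sets C9, enediolate propargylation anti to the furan sets quaternary C8, and Arndt–Eistert homologation adds C6. Ring order: C, then D, then A and B together.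

Key step: step 17

Assumption: 4,4-dimethoxycyclohexanone, 3-bromo-1-(trimethylsilyl)prop-1-yne and the bis(trifluoroethyl) phosphonate are taken as catalogue compounds; atom numbers are gibberellane numbers; every compound carrying the 3-methoxyfuran is worked up and chromatographed acid-free (Et3N-treated silica).

**Route**

Step 1
Reactants: 1 3-bromofuran
Product: 2 3-methoxyfuran
Conditions: NaOMe, CuBr (10 mol%), MeOH/NMP, 100 °C, sealed tube
Reagents that add atoms: sodium methoxide, C[O-].[Na+]
Why: Ullmann-type copper-catalysed methoxylation of the heteroaryl bromide should exchange Br for OMe without touching the furan ring, and no stereocenter is involved.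

Step 2
Reactants: 3 4,4-dimethoxycyclohexanone
Product: 4 methyl 5,5-dimethoxy-2-oxocyclohexane-1-carboxylate
Conditions: NaH, (MeO)2CO, THF, reflux; AcOH quench
Reagents that add atoms: dimethyl carbonate, COC(=O)OC
Why: Claisen-type C-acylation of the ketone enolate with dimethyl carbonate is driven by deprotonation of the β-keto ester, the dimethyl ketal is inert to base, and the single centre formed is enolisable and removed in step 3.

Step 3
Reactants: 4 methyl 5,5-dimethoxy-2-oxocyclohexane-1-carboxylate
Product: 5 methyl 5,5-dimethoxy-2-(trifluoromethylsulfonyloxy)cyclohex-1-ene-1-carboxylate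
Conditions: NaH, THF, 0 °C; PhNTf2, 0 °C to rt
Reagents that add atoms: N-phenylbis(trifluoromethanesulfonimide), O=S(=O)(N(c1ccccc1)S(=O)(=O)C(F)(F)F)C(F)(F)F
Why: O-sulfonylation of the β-keto ester enolate should give the tetrasubstituted enol triflate under basic conditions that spare the ketal.

Step 4
Reactants: 2 3-methoxyfuran; 5 methyl 5,5-dimethoxy-2-(trifluoromethylsulfonyloxy)cyclohex-1-ene-1-carboxylate
Product: 8 methyl 5,5-dimethoxy-2-(3-methoxyfuran-2-yl)cyclohex-1-ene-1-carboxylate, via 2-lithio-3-methoxyfuran 6 (not isolated), via (3-methoxyfuran-2-yl)zinc chloride 7 (not isolated)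
Conditions: 2, n-BuLi, THF, −78 to 0 °C; ZnCl2, 0 °C; then 5, Pd(PPh3)4 (5 mol%), THF, 50 °C
Reagents that add atoms: none
Why: Lithiation of 3-methoxyfuran goes to C2 (α to the ring oxygen and ortho to OMe), and Negishi coupling of the derived zinc reagent with the activated enol triflate should form the C9–C10 bond under neutral conditions.

Step 5
Reactants: 8 methyl 5,5-dimethoxy-2-(3-methoxyfuran-2-yl)cyclohex-1-ene-1-carboxylate
Product: 9 5,5-dimethoxy-2-(3-methoxyfuran-2-yl)cyclohex-1-ene-1-carboxylic acid
Conditions: LiOH, THF/MeOH/H2O, 40 °C; NaH2PO4 to pH 5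
Reagents that add atoms: lithium hydroxide, [Li+].[OH-]
Why: Saponification by acyl–oxygen cleavage frees the acid needed to bind the hydrogenation catalyst, and the ketal and the methoxyfuran are stable to base and to the buffered acidification.

Step 6
Reactants: 9 5,5-dimethoxy-2-(3-methoxyfuran-2-yl)cyclohex-1-ene-1-carboxylic acid
Product: 10 (1S,2R)-5,5-dimethoxy-2-(3-methoxyfuran-2-yl)cyclohexane-1-carboxylic acid (cis)
Conditions: Ru(OAc)2[(S)-BINAP] (2 mol%), H2 (100 bar), Et3N (1 equiv), MeOH, 50 °C; NaH2PO4 work-up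
Reagents that add atoms: none
Why: Carboxylate-directed asymmetric hydrogenation of the tetrasubstituted acrylic acid on the BINAP–ruthenium dicarboxylate delivers H2 syn, which should give the cis acid and fix C9 (the ligand enantiomer is assigned from the sense known for α-alkyl β-substituted acrylic acids), while the C8 centre formed here is planarised again in step 7.

Step 7
Reactants: 10 (1S,2R)-5,5-dimethoxy-2-(3-methoxyfuran-2-yl)cyclohexane-1-carboxylic acid; 11 3-bromo-1-(trimethylsilyl)prop-1-yne
Product: 13 (1S,2R)-5,5-dimethoxy-2-(3-methoxyfuran-2-yl)-1-[3-(trimethylsilyl)prop-2-yn-1-yl]cyclohexane-1-carboxylic acid, via dilithium enediolate 12 (not isolated)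
Conditions: LiN(i-Pr)2 (2.3 equiv), THF, −78 to 0 °C; DMPU; 11, −78 to −20 °C; NaH2PO4 to pH 5
Reagents that add atoms: none
Why: Alkylation of the carboxylic acid dianion should set quaternary C8, because allylic 1,3-strain with the exocyclic enediolate holds the C9 furyl group axial and the propargylic bromide then enters the opposite face, placing C15 trans and the carboxyl carbon (later C5) cis to the furan.

Step 8
Reactants: 13 (1S,2R)-5,5-dimethoxy-2-(3-methoxyfuran-2-yl)-1-[3-(trimethylsilyl)prop-2-yn-1-yl]cyclohexane-1-carboxylic acid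
Product: 15 diazomethyl ketone of 13 (C8–CO–CHN2), via acid chloride 14 (not isolated)
Conditions: 1-chloro-N,N,2-trimethylprop-1-en-1-amine, CH2Cl2, 0 °C; then CH2N2 (3 equiv), Et2O, 0 °C
Reagents that add atoms: diazomethane, C=[N+]=[N-]
Why: This is the first stage of an Arndt–Eistert homologation, in which the α-chloroenamine makes the hindered acid chloride without acid and diazomethane is acylated while its excess removes HCl, so ketal, furan and silylalkyne should survive and C8 is not touched.

Step 9
Reactants: 15 diazomethyl ketone of 13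
Product: 17 methyl 2-{5,5-dimethoxy-2-(3-methoxyfuran-2-yl)-1-[3-(trimethylsilyl)prop-2-yn-1-yl]cyclohexyl}acetate, via ketene 16 (not isolated)
Conditions: hν (350 nm), Et3N (0.1 equiv), MeOH, rt
Reagents that add atoms: methanol, CO
Why: Photochemical Wolff rearrangement moves the tertiary C8 group to the diazo carbon with retention, and methanol traps the ketene as the ester, which inserts C6 between C8 and the carboxyl carbon.

Step 10
Reactants: 17 methyl 2-{5,5-dimethoxy-2-(3-methoxyfuran-2-yl)-1-[3-(trimethylsilyl)prop-2-yn-1-yl]cyclohexyl}acetate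
Product: 18 methyl 2-[5,5-dimethoxy-2-(3-methoxyfuran-2-yl)-1-(prop-2-yn-1-yl)cyclohexyl]acetate
Conditions: K2CO3, MeOH, rt
Reagents that add atoms: none
Why: Methoxide-mediated protodesilylation of the alkynylsilane frees the terminal alkyne, and the methyl ester is unchanged by transesterification in methanol.

Step 11
Reactants: 18 methyl 2-[5,5-dimethoxy-2-(3-methoxyfuran-2-yl)-1-(prop-2-yn-1-yl)cyclohexyl]acetate
Product: 19 methyl 2-[2-(3-methoxyfuran-2-yl)-5-oxo-1-(prop-2-yn-1-yl)cyclohexyl]acetate
Conditions: PPTS (10 mol%), acetone/H2O (10:1), 0 °C to rt; Et3N quench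
Reagents that add atoms: water, O
Why: Acid-catalysed hydrolysis of an acyclic dimethyl ketal (O-protonation, oxocarbenium ion) is far faster than the rate-limiting C-protonation that would hydrolyse the aromatic methoxyfuran, so buffered PPTS should unmask the C13 ketone alone.

Step 12
Reactants: 19 methyl 2-[2-(3-methoxyfuran-2-yl)-5-oxo-1-(prop-2-yn-1-yl)cyclohexyl]acetate
Product: 20 methyl 2-[5-hydroxy-2-(3-methoxyfuran-2-yl)-6-methylidenebicyclo[3.2.1]octan-1-yl]acetate (furyl anti to the two-carbon bridge)
Conditions: SmI2 (3 equiv), HMPA, t-BuOH (2 equiv), THF, 0 °C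
Reagents that add atoms: none
Why: SmI2 ketyl–alkyne reductive cyclisation (5-exo-dig addition of the C13 ketyl radical to C16, then reduction and protonation of the vinyl radical) should close ring D as the bridgehead tertiary allylic alcohol with the 16-methylene group; C13 can form only in the configuration that bridges to C8, and ester and furan are inert to SmI2.

Step 13
Reactants: 20 methyl 2-[5-hydroxy-2-(3-methoxyfuran-2-yl)-6-methylidenebicyclo[3.2.1]octan-1-yl]acetate
Product: 21 2-[5-hydroxy-2-(3-methoxyfuran-2-yl)-6-methylidenebicyclo[3.2.1]octan-1-yl]acetaldehyde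
Conditions: i-Bu2AlH (2.2 equiv), CH2Cl2, −78 °C; aq. KNaC4H4O6
Reagents that add atoms: none
Why: Partial reduction of the ester stops at the aluminium hemiacetal at −78 °C (the first equivalent is taken up by the 13-OH), and the C5 aldehyde cannot close a lactol because the two bridgehead substituents diverge.

Step 14
Reactants: 21 2-[5-hydroxy-2-(3-methoxyfuran-2-yl)-6-methylidenebicyclo[3.2.1]octan-1-yl]acetaldehyde
Product: 22 (2S)-3-hydroxy-2-[5-hydroxy-2-(3-methoxyfuran-2-yl)-6-methylidenebicyclo[3.2.1]octan-1-yl]propanal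
Conditions: aq. CH2O (37%), (R)-α,α-diphenylprolinol trimethylsilyl ether (20 mol%), toluene, pH 7 phosphate buffer, rt
Reagents that add atoms: formaldehyde, C=O
Why: In this enamine-catalysed α-hydroxymethylation the CPh2OSiMe3 group shields one face of the (E)-enamine, so the catalyst rather than the substrate sets C6; the (R)-catalyst is taken because the (S)-catalyst is known to direct electrophiles to the opposite enamine face, and the neutral buffer protects the furan.

Step 15
Reactants: 22 (2S)-3-hydroxy-2-[5-hydroxy-2-(3-methoxyfuran-2-yl)-6-methylidenebicyclo[3.2.1]octan-1-yl]propanal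
Product: 23 (2S)-2-[5-hydroxy-2-(3-methoxyfuran-2-yl)-6-methylidenebicyclo[3.2.1]octan-1-yl]-3-(triethylsilyloxy)propanal
Conditions: Et3SiCl, imidazole, CH2Cl2, −20 °C
Reagents that add atoms: chlorotriethylsilane, CC[Si](Cl)(CC)CC
Why: Silylation is selective for the primary hydroxyl over the bridgehead tertiary one and blocks retro-aldol and dehydration of the β-hydroxy aldehyde, and the cold, weakly basic medium should not epimerise C6.

Step 16
Reactants: 23 (2S)-2-[5-hydroxy-2-(3-methoxyfuran-2-yl)-6-methylidenebicyclo[3.2.1]octan-1-yl]-3-(triethylsilyloxy)propanal; 24 methyl 2-[bis(2,2,2-trifluoroethoxy)phosphoryl]propanoate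
Product: 26 methyl (2Z,4S)-4-[5-hydroxy-2-(3-methoxyfuran-2-yl)-6-methylidenebicyclo[3.2.1]octan-1-yl]-2-methyl-5-(triethylsilyloxy)pent-2-enoate, via potassium phosphonate carbanion 25 (not isolated)
Conditions: 24, KN(SiMe3)2, 18-crown-6, THF, −78 °C; then 23, −78 °C
Reagents that add atoms: none
Why: In the Still–Gennari olefination the electron-poor phosphonate under dissociating conditions eliminates from the kinetic adduct and should give the (Z)-enoate with C19 cis to C6; C6 is not epimerised at −78 °C and the tertiary 13-OH is too weak an acid to quench the phosphonate anion.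

Step 17
Reactants: 26 methyl (2Z,4S)-4-[5-hydroxy-2-(3-methoxyfuran-2-yl)-6-methylidenebicyclo[3.2.1]octan-1-yl]-2-methyl-5-(triethylsilyloxy)pent-2-enoate
Product: 27 oxygen-bridged A/B cycloadduct (C10–O–C3 bridge α, C1 methyl enol ether, C19 methyl ester α and C18 β on C4, 5β-H, 6β-CH2OSiEt3, 13-OH, 16-methylene)
Conditions: PhMe (5 mM), BHT, Et3N (trace), 90 °C, sealed tube, dark
Reagents that add atoms: none
Why: The step is a concerted, asynchronous, normal-demand [4+2] cycloaddition of the electron-rich 3-methoxyfuran (C10=C1–C2=C3) with the tethered (Z)-enoate C5=C4, that is, an intramolecular Diels–Alder reaction of a furan in the fused mode with a three-atom tether (C9, C8, C6); the polarity is matched because the largest HOMO coefficient of the 3-alkoxyfuran lies at C10 and the largest LUMO coefficient of the enoate at C5. Ring B (C5, C6, C8, C9, C10) closes as a five-membered ring through the tether in the exo mode with respect to the oxygen bridge, the only mode the short tether allows, and ring A closes as the cyclohexene of the 7-oxanorbornene through the new bonds C5–C10 and C3–C4. C10 and C3 are set together by suprafacial addition to one furan face, and C9 chooses that face: the transition state that turns the C1–OMe edge of the furan towards H9 and the ring oxygen towards C11 is preferred and places the bridge oxygen α. C5 follows from the exo mode (C6 syn to the bridge) and from allylic 1,3-strain at C6, which keeps H6 in the enoate plane next to C19 so that the furan adds to the face carrying C8, and C4 follows from the (Z)-geometry, which puts C19 on the bridge face and C18 opposite. The step needs exo and π-facial selectivity, secured by the tether length, the C9 and C6 centres and the 3-methoxy group, and it needs the adduct to outlast cycloreversion, which is helped by the gem-disubstitution at C8 in the tether and by taking 27 directly into step 18.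

Step 18
Reactants: 27 oxygen-bridged A/B cycloadduct
Product: 30 19,10-lactone 2-en-1-one with 7-CH2OH and 13-OH, via oxabridged 1-ketone 28 (not isolated), via 10-hydroxy enone ester 29 (not isolated)
Conditions: 0.5 M aq. oxalic acid, THF, 0 °C to rt; NaHCO3 work-up; then DBU, CH2Cl2, rt
Reagents that add atoms: water, O
Why: Mild acid hydrolyses the strained enol ether (and the triethylsilyl ether) to the 7-oxanorbornan-2-one, and DBU then effects the known E1cB opening of such ketones by β-elimination of the C3–O bridge bond, giving the 2-en-1-one and a C10 alkoxide that is cis to C19 and closes the γ-lactone by transesterification, with C10, C4, C5 and C6 untouched and the C3 centre removed.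

Step 19
Reactants: 30 19,10-lactone 2-en-1-one
Product: 31 3β-(pinacolboryl) 1-ketone of the 19,10-lactone
Conditions: CuCl (10 mol%), NaOt-Bu (20 mol%), Xantphos (10 mol%), B2pin2 (1.5 equiv), MeOH (4 equiv), THF, rt
Reagents that add atoms: bis(pinacolato)diboron, CC1(C)OB(B2OC(C)(C)C(C)(C)O2)OC1(C)C
Why: In this copper-catalysed conjugate borylation the Cu–Bpin species adds to C3 and methanol protonates the enolate, and boron should enter from the β face, anti to the α-lactone bridge of the 6-oxabicyclo[3.2.1]octanone, which sets C3 with boron cis to C18; free hydroxyl groups are tolerated.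

Step 20
Reactants: 31 3β-(pinacolboryl) 1-ketone of the 19,10-lactone
Product: 33 1β,3β,13-trihydroxy 7-CH2OH 19,10-lactone (7-deoxo-GA55 alcohol), via 1β-hydroxy 3β-boronate 32 (not isolated)
Conditions: LiBH(s-Bu)3 (4 equiv), THF, −78 °C; then NaBO3·4H2O, THF/pH 7 buffer, 0 °C to rt
Reagents that add atoms: sodium perborate, [Na+].[O-]OB=O
Why: The axial 3β-boronate blocks axial (β) approach to C1 and the bulky trialkylborohydride prefers equatorial attack, so hydride should come from the α face and give the axial 1β-alcohol, and perborate oxidation of the C–B bond with retention then gives 3β-OH under conditions too mild for retro-aldol epimerisation at C3.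

Step 21
Reactants: 33 1β,3β,13-trihydroxy 7-CH2OH 19,10-lactone
Product: 35 GA55, via 7-aldehyde 34 (not isolated)
Conditions: TEMPO (20 mol%), PhI(OAc)2 (2.5 equiv), MeCN/H2O (1:1), rt
Reagents that add atoms: water, O
Why: Oxoammonium (TEMPO) oxidation with PhI(OAc)2 as terminal oxidant is selective for the primary alcohol over the hindered axial secondary and the tertiary alcohols and in water carries the aldehyde hydrate on to the acid; no hydroxyl is placed to trap the aldehyde as a lactol, and C6 already has the more stable configuration.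

**Compound list**

1 | 3-bromofuran | Brc1ccoc1 | starting material
2 | 3-methoxyfuran | COc1ccoc1 | intermediate
3 | 4,4-dimethoxycyclohexanone | COC1(OC)CCC(=O)CC1 | starting material
4 | methyl 5,5-dimethoxy-2-oxocyclohexane-1-carboxylate (racemic, enolisable) | COC(=O)C1CC(OC)(OC)CCC1=O | intermediate
5 | methyl 5,5-dimethoxy-2-(trifluoromethylsulfonyloxy)cyclohex-1-ene-1-carboxylate | COC(=O)C1=C(OS(=O)(=O)C(F)(F)F)CCC(OC)(OC)C1 | intermediate
6 | 2-lithio-3-methoxyfuran | [Li]c1occc1OC | intermediate
7 | (3-methoxyfuran-2-yl)zinc chloride | Cl[Zn]c1occc1OC | intermediate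
8 | methyl 5,5-dimethoxy-2-(3-methoxyfuran-2-yl)cyclohex-1-ene-1-carboxylate | COC(=O)C1=C(c2occc2OC)CCC(OC)(OC)C1 | intermediate
9 | 5,5-dimethoxy-2-(3-methoxyfuran-2-yl)cyclohex-1-ene-1-carboxylic acid | OC(=O)C1=C(c2occc2OC)CCC(OC)(OC)C1 | intermediate
10 | (1S,2R)-5,5-dimethoxy-2-(3-methoxyfuran-2-yl)cyclohexane-1-carboxylic acid (cis) | OC(=O)[C@H]1CC(OC)(OC)CC[C@H]1c1occc1OC | intermediate
11 | 3-bromo-1-(trimethylsilyl)prop-1-yne | C[Si](C)(C)C#CCBr | starting material
12 | dilithium enediolate of 10 | [Li+].[Li+].[O-]C([O-])=C1CC(OC)(OC)CC[C@H]1c1occc1OC | intermediate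
13 | (1S,2R)-5,5-dimethoxy-2-(3-methoxyfuran-2-yl)-1-[3-(trimethylsilyl)prop-2-yn-1-yl]cyclohexane-1-carboxylic acid (propargyl trans, CO2H cis to furyl) | C[Si](C)(C)C#CC[C@]1(C(=O)O)CC(OC)(OC)CC[C@H]1c1occc1OC | intermediate
14 | acid chloride of 13 | C[Si](C)(C)C#CC[C@]1(C(=O)Cl)CC(OC)(OC)CC[C@H]1c1occc1OC | intermediate
15 | diazomethyl ketone of 13 (same configuration) | C[Si](C)(C)C#CC[C@]1(C(=O)C=[N+]=[N-])CC(OC)(OC)CC[C@H]1c1occc1OC | intermediate
16 | ketene from 15 (C8–CH=C=O) | C[Si](C)(C)C#CC[C@]1(C=C=O)CC(OC)(OC)CC[C@H]1c1occc1OC | intermediate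
17 | methyl 2-{5,5-dimethoxy-2-(3-methoxyfuran-2-yl)-1-[3-(trimethylsilyl)prop-2-yn-1-yl]cyclohexyl}acetate (CH2CO2Me cis, propargyl trans to furyl) | C[Si](C)(C)C#CC[C@]1(CC(=O)OC)CC(OC)(OC)CC[C@H]1c1occc1OC | intermediate
18 | methyl 2-[5,5-dimethoxy-2-(3-methoxyfuran-2-yl)-1-(prop-2-yn-1-yl)cyclohexyl]acetate (same configuration) | C#CC[C@]1(CC(=O)OC)CC(OC)(OC)CC[C@H]1c1occc1OC | intermediate
19 | methyl 2-[2-(3-methoxyfuran-2-yl)-5-oxo-1-(prop-2-yn-1-yl)cyclohexyl]acetate (same configuration) | C#CC[C@]1(CC(=O)OC)CC(=O)CC[C@H]1c1occc1OC | intermediate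
20 | methyl 2-[5-hydroxy-2-(3-methoxyfuran-2-yl)-6-methylidenebicyclo[3.2.1]octan-1-yl]acetate (furyl anti to the two-carbon bridge) | C=C1C[C@@]2(C[C@@]1(O)CC[C@H]2c1occc1OC)CC(=O)OC | intermediate
21 | 2-[5-hydroxy-2-(3-methoxyfuran-2-yl)-6-methylidenebicyclo[3.2.1]octan-1-yl]acetaldehyde | C=C1C[C@@]2(C[C@@]1(O)CC[C@H]2c1occc1OC)CC=O | intermediate
22 | (2S)-3-hydroxy-2-[5-hydroxy-2-(3-methoxyfuran-2-yl)-6-methylidenebicyclo[3.2.1]octan-1-yl]propanal | C=C1C[C@@]2(C[C@@]1(O)CC[C@H]2c1occc1OC)[C@@H](CO)C=O | intermediate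
23 | (2S)-2-[5-hydroxy-2-(3-methoxyfuran-2-yl)-6-methylidenebicyclo[3.2.1]octan-1-yl]-3-(triethylsilyloxy)propanal | C=C1C[C@@]2(C[C@@]1(O)CC[C@H]2c1occc1OC)[C@@H](CO[Si](CC)(CC)CC)C=O | intermediate
24 | methyl 2-[bis(2,2,2-trifluoroethoxy)phosphoryl]propanoate | COC(=O)C(C)P(=O)(OCC(F)(F)F)OCC(F)(F)F | starting material
25 | potassium salt of the carbanion of 24 | [K+].COC(=O)[C-](C)P(=O)(OCC(F)(F)F)OCC(F)(F)F | intermediate
26 | methyl (2Z,4S)-4-[5-hydroxy-2-(3-methoxyfuran-2-yl)-6-methylidenebicyclo[3.2.1]octan-1-yl]-2-methyl-5-(triethylsilyloxy)pent-2-enoate (cycloaddition precursor) | C=C1C[C@@]2(C[C@@]1(O)CC[C@H]2c1occc1OC)[C@@H](CO[Si](CC)(CC)CC)/C=C(/C)C(=O)OC | intermediate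
27 | oxygen-bridged A/B cycloadduct (10α,3α-epoxide, C1 methyl enol ether, 4α-CO2Me, 4β-Me, 5β-H, 6β-CH2OSiEt3, 13-OH, 16-methylene) | C=C1C[C@]23C[C@@]1(O)CC[C@H]2[C@]45O[C@H](C=C4OC)[C@@](C)(C(=O)OC)[C@H]5[C@@H]3CO[Si](CC)(CC)CC | intermediate
28 | oxabridged 1-ketone (10α,3α-epoxide, 1-oxo, 4α-CO2Me, 7-CH2OH, 13-OH) | C=C1C[C@]23C[C@@]1(O)CC[C@H]2[C@]45O[C@H](CC4=O)[C@@](C)(C(=O)OC)[C@H]5[C@@H]3CO | intermediate
29 | 10α-hydroxy 2-en-1-one 19-methyl ester (7-CH2OH, 13-OH) | C=C1C[C@]23C[C@@]1(O)CC[C@H]2[C@]4(O)C(=O)C=C[C@@](C)(C(=O)OC)[C@H]4[C@@H]3CO | intermediate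
30 | 19,10-lactone 2-en-1-one (7-CH2OH, 13-OH, 16-methylene) | C=C1C[C@]23C[C@@]1(O)CC[C@H]2[C@@]12OC(=O)[C@@](C)([C@H]1[C@@H]3CO)C=CC2=O | intermediate
31 | 3β-(pinacolboryl) 1-ketone of the 19,10-lactone | C=C1C[C@]23C[C@@]1(O)CC[C@H]2[C@@]12OC(=O)[C@@](C)([C@H]1[C@@H]3CO)[C@@H](B4OC(C)(C)C(C)(C)O4)CC2=O | intermediate
32 | 1β-hydroxy 3β-(pinacolboryl) 19,10-lactone | C=C1C[C@]23C[C@@]1(O)CC[C@H]2[C@@]12OC(=O)[C@@](C)([C@H]1[C@@H]3CO)[C@@H](B4OC(C)(C)C(C)(C)O4)C[C@H]2O | intermediate
33 | 1β,3β,13-trihydroxy 7-CH2OH 19,10-lactone | C=C1C[C@]23C[C@@]1(O)CC[C@H]2[C@@]12OC(=O)[C@@](C)([C@H]1[C@@H]3CO)[C@@H](O)C[C@H]2O | intermediate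
34 | 7-aldehyde of 33 | C=C1C[C@]23C[C@@]1(O)CC[C@H]2[C@@]12OC(=O)[C@@](C)([C@H]1[C@@H]3C=O)[C@@H](O)C[C@H]2O | intermediate
35 | GA55 | C=C1C[C@]23C[C@@]1(O)CC[C@H]2[C@@]12OC(=O)[C@@](C)([C@H]1[C@@H]3C(=O)O)[C@@H](O)C[C@H]2O | target

**Step count**

Total step count: 21. Longest linear sequence: 20 steps (3 to 35, steps 2–21); step 1 is a one-step side branch that joins at step 4.

**Steps most likely to fail**

Step 17 (key cycloaddition). The trisubstituted enoate may add too slowly, so that cycloreversion keeps the equilibrium on the side of 26 and prolonged heating erodes the methoxyfuran. The fallback sets out from 23 and returns at 30. Aldehyde 23 is olefinated under the same Still–Gennari conditions with 2,2,2-trifluoroethyl 2-[bis(2,2,2-trifluoroethoxy)phosphoryl]propanoate (from tris(2,2,2-trifluoroethyl) phosphite and 2,2,2-trifluoroethyl 2-bromopropanoate) to give the (Z)-2,2,2-trifluoroethyl enoate F1. Its lower LUMO should speed the cycloaddition in toluene to the oxygen-bridged adduct with a trifluoroethyl ester at C19 F2. In F2 the activated ester is taken by the C10 alkoxide as soon as the bridge opens, so the oxalic acid then DBU treatment of step 18, applied to the crude mixture, should drain the equilibrium and give 30 with loss of trifluoroethanol.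

Step 6 (asymmetric hydrogenation). Turnover may be slow and enantioface discrimination weak at the tetrasubstituted, heteroaryl-bearing alkene. The fallback sets out from 8 and returns at 13. Conjugate reduction of 8 with Mg in MeOH, with equilibration by the Mg(OMe)2 formed, should give the racemic trans ester F3. LiOH then gives the racemic trans acid F4. This is resolved by crystallisation of its salt with 1-phenylethylamine, the amine enantiomer being chosen for the less soluble salt of the (9R) acid; this is the 1-phenylethylammonium salt F5. Buffered liberation gives the (1R,2R)-trans acid F6. Under the conditions of step 7, F6 gives the same enediolate 12 and hence 13, because C8 is planarised there.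

Step 14 (organocatalytic hydroxymethylation). Enamine formation at the neopentyl-type aldehyde may be slow and a mismatch of catalyst and substrate may lower facial selectivity, with dehydration to the α-methylene aldehyde as a drain. The fallback sets out from 20 and returns at 23.
- LiOH gives the acid F7.
- Pivaloyl chloride/Et3N and then lithiated (S)-4-benzyloxazolidin-2-one give the imide F8.
- An Evans boron aldol reaction with monomeric formaldehyde (Bu2BOTf, i-Pr2NEt, CH2Cl2, −78 °C) gives the hydroxymethyl imide F9, with C6 set by the auxiliary.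
- Et3SiCl/imidazole gives the silyl ether F10.
- LiBH4 in THF/MeOH removes the auxiliary reductively and gives the primary alcohol F11.
- SO3·pyridine, DMSO and i-Pr2NEt at 0 °C oxidise F11 to 23.

Further compounds
F1 | step 17 | 2,2,2-trifluoroethyl (2Z,4S)-4-[5-hydroxy-2-(3-methoxyfuran-2-yl)-6-methylidenebicyclo[3.2.1]octan-1-yl]-2-methyl-5-(triethylsilyloxy)pent-2-enoate | C=C1C[C@@]2(C[C@@]1(O)CC[C@H]2c1occc1OC)[C@@H](CO[Si](CC)(CC)CC)/C=C(/C)C(=O)OCC(F)(F)F
F2 | step 17 | oxygen-bridged A/B cycloadduct with 4α-CO2CH2CF3 (otherwise as 27) | C=C1C[C@]23C[C@@]1(O)CC[C@H]2[C@]45O[C@H](C=C4OC)[C@@](C)(C(=O)OCC(F)(F)F)[C@H]5[C@@H]3CO[Si](CC)(CC)CC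
F3 | step 6 | racemic trans methyl 5,5-dimethoxy-2-(3-methoxyfuran-2-yl)cyclohexane-1-carboxylate | COC(=O)[C@@H]1CC(OC)(OC)CC[C@H]1c1occc1OC.COC(=O)[C@H]1CC(OC)(OC)CC[C@@H]1c1occc1OC
F4 | step 6 | racemic trans 5,5-dimethoxy-2-(3-methoxyfuran-2-yl)cyclohexane-1-carboxylic acid | OC(=O)[C@@H]1CC(OC)(OC)CC[C@H]1c1occc1OC.OC(=O)[C@H]1CC(OC)(OC)CC[C@@H]1c1occc1OC
F5 | step 6 | 1-phenylethylammonium (1R,2R)-5,5-dimethoxy-2-(3-methoxyfuran-2-yl)cyclohexane-1-carboxylate (one amine enantiomer; the structure does not show its hand) | [O-]C(=O)[C@@H]1CC(OC)(OC)CC[C@H]1c1occc1OC.CC([NH3+])c1ccccc1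
F6 | step 6 | (1R,2R)-5,5-dimethoxy-2-(3-methoxyfuran-2-yl)cyclohexane-1-carboxylic acid (trans) | OC(=O)[C@@H]1CC(OC)(OC)CC[C@H]1c1occc1OC
F7 | step 14 | 2-[5-hydroxy-2-(3-methoxyfuran-2-yl)-6-methylidenebicyclo[3.2.1]octan-1-yl]acetic acid | C=C1C[C@@]2(C[C@@]1(O)CC[C@H]2c1occc1OC)CC(=O)O
F8 | step 14 | (S)-4-benzyl-3-{2-[5-hydroxy-2-(3-methoxyfuran-2-yl)-6-methylidenebicyclo[3.2.1]octan-1-yl]acetyl}oxazolidin-2-one | C=C1C[C@@]2(C[C@@]1(O)CC[C@H]2c1occc1OC)CC(=O)N1C(=O)OC[C@@H]1Cc1ccccc1
F9 | step 14 | α-hydroxymethyl imide (C6 as in 22) | C=C1C[C@@]2(C[C@@]1(O)CC[C@H]2c1occc1OC)[C@@H](CO)C(=O)N1C(=O)OC[C@@H]1Cc1ccccc1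
F10 | step 14 | α-(triethylsilyloxymethyl) imide | C=C1C[C@@]2(C[C@@]1(O)CC[C@H]2c1occc1OC)[C@@H](CO[Si](CC)(CC)CC)C(=O)N1C(=O)OC[C@@H]1Cc1ccccc1
F11 | step 14 | 2-[5-hydroxy-2-(3-methoxyfuran-2-yl)-6-methylidenebicyclo[3.2.1]octan-1-yl]-3-(triethylsilyloxy)propan-1-ol (C6 as in 23) | C=C1C[C@@]2(C[C@@]1(O)CC[C@H]2c1occc1OC)[C@@H](CO[Si](CC)(CC)CC)CO
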